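The pyran ring of the chroman (O1, C2, C3, C4, C4a, C8a) is cut at C2–C3 and C4–C4a. This exposes the feature exploited: O1–C2, flanked by ring A and the 2,4-dimethoxyphenyl ring, is a latent O-aryl oxocarbenium ion, while C3, C4 and the styryl group are a 1,5-diarylpenta-1,3-diene. A chiral Brønsted acid ionises a methyl 3-methoxyphenyl acetal of 2,4-dimethoxybenzaldehyde; Prins addition of the diene and Friedel–Crafts closure by ring A then form both C–C bonds, the pyran ring and all three stereocentres in one operation. Phenols travel as pivalates, removed last.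

Key step: step 8

Assumption: the sense of induction of the chiral acid cannot be predicted; the enantiomer that delivers the (2R,3R,4R) series is fixed in a trial run, and the route is written for it.

Remarks: chroman numbering is used (O1, C2, C3, C4, C4a, C5–C8, C8a). The target is (2R,3R,4R): 2,3-trans-3,4-trans, all three substituents equatorial, 7-methoxy. Both diene phenols are carried as pivalates: these survive the ylide base and the acid, keep the two phenol rings poor Friedel–Crafts partners, and come off by mild methanolysis. Because the two aryl groups of the diene are identical, a 1,5-hydrogen shift along the chain regenerates the same compound.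

Step 1
Reactants: 1 2,4-dimethoxybenzaldehyde
Product: 2 2,4-dimethoxybenzaldehyde dimethyl acetal [1-(dimethoxymethyl)-2,4-dimethoxybenzene]
Conditions: HC(OMe)3 (1.5 equiv), p-TsOH·H2O (1 mol%), MeOH, rt; NaOMe quench, distil
Reagents that add atoms: trimethyl orthoformate, COC(OC)OC; methanol, CO
Why: Acid-catalysed acetalisation is driven to completion, even for this electron-rich aldehyde, because the orthoformate consumes the water irreversibly as methyl formate.

Step 2
Reactants: 2 2,4-dimethoxybenzaldehyde dimethyl acetal; 3 3-methoxyphenol
Product: 6 racemic methyl 3-methoxyphenyl acetal of 2,4-dimethoxybenzaldehyde [1-[methoxy(3-methoxyphenoxy)methyl]-2,4-dimethoxybenzene], via α-chloro ether 4 (not isolated), via sodium 3-methoxyphenoxide 5 (not isolated)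
Conditions: AcCl (1.1 equiv), SOCl2 (2 mol%), CH2Cl2, 0 °C to rt, evaporate cold; then 3 + NaH (1.1 equiv each), THF, 0 °C, add 4 at −78 °C, warm to 0 °C; NaHCO3 work-up, Et3N-deactivated silica
Reagents that add atoms: none
Why: Acetyl chloride exchanges one methoxy group of the acetal for chloride (α-halo ether formation, methyl acetate as by-product) and the pre-formed hard phenoxide then displaces chloride at oxygen in a Williamson-type O-alkylation under basic conditions that protect the acid-labile product; the acetal carbon is formed racemic, which is immaterial because it is ionised in step 8.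

Step 3
Reactants: 7 4-hydroxybenzaldehyde
Product: 8 4-formylphenyl pivalate
Conditions: PivCl (1.1 equiv), Et3N (1.3 equiv), 4-(dimethylamino)pyridine (5 mol%), CH2Cl2, 0 °C to rt
Reagents that add atoms: pivaloyl chloride, CC(C)(C)C(Cl)=O
Why: Amine-mediated acylation (esterification) of the phenol is fast and leaves the aldehyde untouched.

Step 4
Reactants: 8 4-formylphenyl pivalate
Product: 9 4-[(E)-3-oxoprop-1-en-1-yl]phenyl pivalate [(E)-4-(pivaloyloxy)cinnamaldehyde]
Conditions: Ph3P=CHCHO (1.1 equiv), toluene, 80 °C
Reagents that add atoms: (triphenylphosphoranylidene)acetaldehyde, O=CC=P(c1ccccc1)(c1ccccc1)c1ccccc1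
Why: Wittig olefination with the stabilised formylmethylene ylide should give the (E)-enal, and the aromatic aldehyde reacts faster than the conjugated product, so a second homologation should stay minor.

Step 5
Reactants: 10 4-(2-bromoethyl)phenol
Product: 11 4-(2-bromoethyl)phenyl pivalate
Conditions: PivCl (1.1 equiv), pyridine (2 equiv), 4-(dimethylamino)pyridine (5 mol%), CH2Cl2, 0 °C to rt
Reagents that add atoms: pivaloyl chloride, CC(C)(C)C(Cl)=O
Why: Esterification of the phenol under weakly basic conditions avoids a free phenoxide and hence spirocyclisation or elimination at the primary bromide.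

Step 6
Reactants: 11 4-(2-bromoethyl)phenyl pivalate
Product: 12 {2-[4-(pivaloyloxy)phenyl]ethyl}triphenylphosphonium bromide
Conditions: PPh3 (1.2 equiv), MeCN, reflux; precipitate with Et2O
Reagents that add atoms: triphenylphosphine, c1ccc(cc1)P(c1ccccc1)c1ccccc1
Why: SN2 quaternisation of the phosphine by the primary bromide (phosphonium salt formation) is neutral and leaves the aryl ester intact.

Step 7
Reactants: 12 {2-[4-(pivaloyloxy)phenyl]ethyl}triphenylphosphonium bromide; 9 (E)-4-(pivaloyloxy)cinnamaldehyde
Product: 15 (1E,3E)-1,5-bis[4-(pivaloyloxy)phenyl]penta-1,3-diene, via phosphonium ylide 13 (not isolated), via (1E,3Z)-diene 14 (not isolated)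
Conditions: NaN(SiMe3)2 (1.0 equiv), THF, −78 °C; 9, −78 °C to rt; aqueous work-up; then I2 (5 mol%), CH2Cl2, rt, daylight; Na2S2O3 wash
Reagents that add atoms: none
Why: Wittig olefination of the non-stabilised ylide with the enal (1,2-addition) should form the new C3=C4 bond mainly as the (Z)-isomer, and iodine-catalysed reversible radical addition then equilibrates it to the thermodynamically preferred (1E,3E)-diene; the hindered aryl pivalates tolerate the cold amide base.

Step 8
Reactants: 6 racemic methyl 3-methoxyphenyl acetal of 2,4-dimethoxybenzaldehyde; 15 (1E,3E)-1,5-bis[4-(pivaloyloxy)phenyl]penta-1,3-diene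
Product: 18 4-{[(2R,3R,4R)-2-(2,4-dimethoxyphenyl)-7-methoxy-4-{(E)-2-[4-(pivaloyloxy)phenyl]ethenyl}-3,4-dihydro-2H-chromen-3-yl]methyl}phenyl pivalate (caraganin C bis-pivalate), via O-aryl oxocarbenium ion 16 (not isolated), via allyl cation 17 (not isolated)
Conditions: 3,3'-bis(2,4,6-triisopropylphenyl)-1,1'-binaphthyl-2,2'-diyl N-triflylphosphoramide (10 mol%) as the enantiomer that leads to the (2R,3R,4R) series, powdered 5 Å molecular sieves, toluene, −60 to −30 °C; 6 added slowly to 15 (1.5 equiv) and the acid; Et3N quench cold
Reagents that add atoms: none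
Why: Proposed new method: the acid should protonate the more basic methoxy oxygen of 6, the sieves take up the methanol, and the O-aryl oxocarbenium ion 16 remains paired with the chiral phosphoramide anion; the benzyl-bearing diene terminus (future C3) then adds to C2 in a Prins step, the only mode that gives an aryl-conjugated allyl cation (17), and ring A alkylates the near allyl terminus (future C4), the proton lost on rearomatisation regenerating the acid. The closest known reactions are the SnCl4-promoted diastereoselective oxa-Povarov annulation of O-aryl O-methyl acetals with alkenes, chiral-phosphoric-acid Povarov reactions of N-aryl imines and chiral-Brønsted-acid Prins reactions of oxocarbenium ions; an enantioselective oxa-Povarov reaction has not been shown. The pyran ring closes by a six-membered Friedel–Crafts alkylation that is exo with respect to the allyl cation, through the ring-A carbon para to the methoxy group, attack at the far allyl terminus being excluded because it would need an eight-membered ring. C2 and C3 arise in the Prins step, where the chiral anion has to select the faces of cation and diene, and C4 arises in the closure through a chair-like transition state that places aryl, benzyl and styryl equatorial (2,3-trans-3,4-trans); C2 can also settle into the equatorial position by reversible acid ionisation of the O1–C2 bond, so the absolute configuration rests mainly on the face of the diene chosen at C3. The selectivities needed are site selectivity on the diene (secured by cation stability), regioselectivity on ring A (secured by the para-directing methoxy group and the crowding of the carbon between the two oxygens), retention of the (E)-styryl bond (secured by the configurational stability of the E allyl cation) and enantioselectivity, which depends on ion pairing alone and is the unproven element.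

Step 9
Reactants: 18 caraganin C bis-pivalate
Product: 19 caraganin C
Conditions: K2CO3 (3 equiv), MeOH/THF, rt, argon; aq. NH4Cl
Reagents that add atoms: none
Why: Base-mediated transesterification (methanolysis) of the two aryl pivalates frees the phenols, while the aryl methyl ethers, the (E)-alkene and the three stereocentres, none of which carries an acidic hydrogen or a leaving group, should be untouched.

Compound list
1 | 2,4-dimethoxybenzaldehyde | COc1ccc(C=O)c(OC)c1 | starting material
2 | 2,4-dimethoxybenzaldehyde dimethyl acetal | COc1ccc(C(OC)OC)c(OC)c1 | intermediate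
3 | 3-methoxyphenol | COc1cccc(O)c1 | starting material
4 | α-chloro ether, racemic 1-[chloro(methoxy)methyl]-2,4-dimethoxybenzene | COc1ccc(C(Cl)OC)c(OC)c1 | intermediate (not isolated)
5 | sodium 3-methoxyphenoxide | COc1cccc([O-])c1.[Na+] | intermediate (not isolated)
6 | racemic methyl 3-methoxyphenyl acetal of 2,4-dimethoxybenzaldehyde | COc1cccc(OC(OC)c2ccc(OC)cc2OC)c1 | intermediate
7 | 4-hydroxybenzaldehyde | O=Cc1ccc(O)cc1 | starting material
8 | 4-formylphenyl pivalate | CC(C)(C)C(=O)Oc1ccc(C=O)cc1 | intermediate
9 | 4-[(E)-3-oxoprop-1-en-1-yl]phenyl pivalate | CC(C)(C)C(=O)Oc1ccc(/C=C/C=O)cc1 | intermediate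
10 | 4-(2-bromoethyl)phenol | Oc1ccc(CCBr)cc1 | starting material
11 | 4-(2-bromoethyl)phenyl pivalate | CC(C)(C)C(=O)Oc1ccc(CCBr)cc1 | intermediate
12 | {2-[4-(pivaloyloxy)phenyl]ethyl}triphenylphosphonium bromide | CC(C)(C)C(=O)Oc1ccc(CC[P+](c2ccccc2)(c2ccccc2)c2ccccc2)cc1.[Br-] | intermediate
13 | phosphonium ylide, 4-[2-(triphenylphosphoranylidene)ethyl]phenyl pivalate | CC(C)(C)C(=O)Oc1ccc(CC=P(c2ccccc2)(c2ccccc2)c2ccccc2)cc1 | intermediate (not isolated)
14 | (1E,3Z)-1,5-bis[4-(pivaloyloxy)phenyl]penta-1,3-diene | CC(C)(C)C(=O)Oc1ccc(C/C=C\C=C\c2ccc(OC(=O)C(C)(C)C)cc2)cc1 | intermediate (not isolated)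
15 | (1E,3E)-1,5-bis[4-(pivaloyloxy)phenyl]penta-1,3-diene | CC(C)(C)C(=O)Oc1ccc(C/C=C/C=C/c2ccc(OC(=O)C(C)(C)C)cc2)cc1 | intermediate
16 | O-aryl oxocarbenium ion (cation of the ion pair with the phosphoramide anion) | COc1cccc(c1)[O+]=Cc1ccc(OC)cc1OC | intermediate (not isolated)
17 | allyl cation from Prins addition (cation of the ion pair; C2 and C3 as in 18) | COc1cccc(c1)O[C@@H](c1ccc(OC)cc1OC)[C@H](Cc1ccc(OC(=O)C(C)(C)C)cc1)[CH+]/C=C/c1ccc(OC(=O)C(C)(C)C)cc1 | intermediate (not isolated)
18 | caraganin C bis-pivalate, (2R,3R,4R) | COc1ccc2c(c1)O[C@@H](c1ccc(OC)cc1OC)[C@H](Cc1ccc(OC(=O)C(C)(C)C)cc1)[C@H]2/C=C/c1ccc(OC(=O)C(C)(C)C)cc1 | intermediate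
19 | caraganin C, 4-{(E)-2-[(2R,3R,4R)-2-(2,4-dimethoxyphenyl)-3-(4-hydroxybenzyl)-7-methoxy-3,4-dihydro-2H-chromen-4-yl]ethenyl}phenol | COc1ccc2c(c1)O[C@@H](c1ccc(OC)cc1OC)[C@H](Cc1ccc(O)cc1)[C@H]2/C=C/c1ccc(O)cc1 | target

Total step count: 9.
Longest linear sequence: 5 steps (10 → 11 → 12 → 15 → 18 → 19, steps 5 to 9; the branch from 7 through steps 3, 4, 7, 8, 9 is equally long).

Steps most likely to fail

Step 8 (proposed new method). Enantiofacial discrimination within the ion pair may be poor. The acetal may ionise by expelling 3-methoxyphenol in place of methanol. The acid may start oligomerisation of the diene, or the cation may alkylate ring A of a second acetal molecule. The fallback sets out from 6 and 15 and uses known chemistry. SnCl4 (1.1 equiv) in CH2Cl2 at −78 °C, the established Lewis-acid oxa-Povarov conditions for O-aryl O-methyl acetals and alkenes, should give racemic caraganin C bis-pivalate F1 with the same all-equatorial relative configuration. Preparative chromatography on an amylose tris(3,5-dimethylphenylcarbamate) chiral stationary phase then separates the enantiomers. The (2R,3R,4R) enantiomer is compound 18, where the route is rejoined; its configuration is to be assigned by comparing the sign of rotation of derived 19 with that of the natural product.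

Step 2. The very electron-rich α-chloro ether may self-condense by Friedel–Crafts alkylation before it meets the phenoxide. The ambident phenoxide may be alkylated at carbon, and the mixed acetal may hydrolyse during purification. The fallback sets out from 3. Mitsunobu etherification with commercial 2,4-dimethoxybenzyl alcohol (PPh3, diisopropyl azodicarboxylate, THF, 0 °C to rt) gives 1-[(2,4-dimethoxybenzyl)oxy]-3-methoxybenzene F2. Benzylic C–H oxidation with 2,3-dichloro-5,6-dicyano-1,4-benzoquinone (DDQ) in CH2Cl2 with methanol, 4 Å molecular sieves and solid NaHCO3 at 0 °C generates the same oxocarbenium ion oxidatively and traps it with methanol. This comes back to the route at 6 without any α-halo ether.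

Step 7. Olefin geometry may not converge on iodine equilibration, the ylide or base may attack the aryl esters, and iodine may react at the doubly activated methylene. The fallback sets out from 11. S-alkylation of 1-phenyl-1H-tetrazole-5-thiol (K2CO3, acetone, rt) gives 4-{2-[(1-phenyl-1H-tetrazol-5-yl)sulfanyl]ethyl}phenyl pivalate F3. Oxidation with H2O2 and catalytic (NH4)6Mo7O24·4H2O in ethanol gives 4-{2-[(1-phenyl-1H-tetrazol-5-yl)sulfonyl]ethyl}phenyl pivalate F4. Julia–Kocienski olefination of F4 with enal 9 (KN(SiMe3)2, DME, −60 °C to rt, base added to the mixture of both partners) should form the C3=C4 bond directly as the (E)-isomer. This comes back to the route at 15 without an ylide or an isomerisation.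

Further compounds
F1 | step 8 | racemic caraganin C bis-pivalate (both enantiomers of the 2,3-trans-3,4-trans chroman) | COc1ccc2c(c1)O[C@@H](c1ccc(OC)cc1OC)[C@H](Cc1ccc(OC(=O)C(C)(C)C)cc1)[C@H]2/C=C/c1ccc(OC(=O)C(C)(C)C)cc1.COc1ccc2c(c1)O[C@H](c1ccc(OC)cc1OC)[C@@H](Cc1ccc(OC(=O)C(C)(C)C)cc1)[C@@H]2/C=C/c1ccc(OC(=O)C(C)(C)C)cc1
F2 | step 2 | 1-[(2,4-dimethoxybenzyl)oxy]-3-methoxybenzene | COc1cccc(OCc2ccc(OC)cc2OC)c1
F3 | step 7 | 4-{2-[(1-phenyl-1H-tetrazol-5-yl)sulfanyl]ethyl}phenyl pivalate | CC(C)(C)C(=O)Oc1ccc(CCSc2nnnn2-c2ccccc2)cc1
F4 | step 7 | 4-{2-[(1-phenyl-1H-tetrazol-5-yl)sulfonyl]ethyl}phenyl pivalate | CC(C)(C)C(=O)Oc1ccc(CCS(=O)(=O)c2nnnn2-c2ccccc2)cc1
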